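**Retrosynthetic overview**

1. Target 16 ← 15 ← 14: the four phenols are freed last, the C5 silyl ether with fluoride and the three benzyl ethers by hydrogenolysis.
2. Ring C is the only ring made and is closed last by forming C2–C3. The strategy rests on C2 being both benzylic to ring B and bonded to O1: it already exists as the OCH2Ph carbon of a C8a O-benzyl ether, 1,6 to a carbenoid at C3. Enantioselective dirhodium-carbenoid C–H insertion of diazoketone 13 gives 14 and sets C2.
3. 13 ← methyl ketone 11 by detrifluoroacetylative diazo transfer. The C5 oxygen carries a silyl group, so only the C8a benzyl ether can react and the side chain ends at C6, not C8.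
4. 11 ← aryl iodide 5 + benzylzinc 10 (Negishi coupling, C6–CH2 bond). 5 ← 2',4',6'-trihydroxyacetophenone by 2',4'-di-O-benzylation, iodination ortho to the remaining phenol and O-silylation. 10 ← 2,3-dihydroxybenzaldehyde. Rings A, B and the catechol ring are bought.

Key step: step 9

Remark: the (2R) sense of induction of Rh2(5S-MEPY)4 in this 1,6-insertion is assumed, and the mirror-image catalyst Rh2(5R-MEPY)4 would be used if the opposite sense is found. The C7 oxygen is carried as a benzyl ether and the C5 oxygen as a triisopropylsilyl (TIPS) ether.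

**Route**

Step 1
Reactants: 1 2',4',6'-trihydroxyacetophenone; 2 benzyl bromide
Product: 3 2',4'-bis(benzyloxy)-6'-hydroxyacetophenone
Conditions: BnBr (2.1 equiv), K2CO3, DMF, rt
Reagents that add atoms: benzyl bromide (2), BrCc1ccccc1
Why: Williamson etherification should stop after two benzylations, because the last phenol is hydrogen-bonded to the ketone and is the least nucleophilic.

Step 2
Reactants: 3 2',4'-bis(benzyloxy)-6'-hydroxyacetophenone
Product: 4 1-[4,6-bis(benzyloxy)-2-hydroxy-3-iodophenyl]ethanone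
Conditions: BnMe3N+ ICl2− (1.05 equiv), NaHCO3, CH2Cl2–MeOH, rt
Reagents that add atoms: benzyltrimethylammonium dichloroiodate, C[N+](C)(C)Cc1ccccc1.Cl[I-]Cl
Why: Electrophilic aromatic iodination of 2-hydroxy-4,6-dialkoxyaryl ketones with this mild iodine source is expected to go to the ring position ortho to the free chelated phenol, which is the future C6.

Step 3
Reactants: 4 1-[4,6-bis(benzyloxy)-2-hydroxy-3-iodophenyl]ethanone
Product: 5 1-[4,6-bis(benzyloxy)-3-iodo-2-(triisopropylsilyloxy)phenyl]ethanone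
Conditions: TIPSOTf, 2,6-lutidine, CH2Cl2, 0 °C to rt
Reagents that add atoms: triisopropylsilyl trifluoromethanesulfonate, CC(C)[Si](OS(=O)(=O)C(F)(F)F)(C(C)C)C(C)C
Why: O-silylation with the silyl triflate and a hindered pyridine base should cap even this chelated, doubly flanked phenol, and the weak base leaves the methyl ketone unenolised.

Step 4
Reactants: 6 2,3-dihydroxybenzaldehyde; 2 benzyl bromide
Product: 7 2,3-bis(benzyloxy)benzaldehyde
Conditions: BnBr (2.2 equiv), K2CO3, DMF, 60 °C
Reagents that add atoms: benzyl bromide (2), BrCc1ccccc1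
Why: Williamson etherification with excess halide and gentle heating should alkylate both catechol oxygens, the chelated one included.

Step 5
Reactants: 7 2,3-bis(benzyloxy)benzaldehyde
Product: 8 [2,3-bis(benzyloxy)phenyl]methanol
Conditions: NaBH4, MeOH–THF, 0 °C
Reagents that add atoms: none
Why: Borohydride reduction of an aryl aldehyde to the benzylic alcohol is fast and leaves the benzyl ethers untouched.

Step 6
Reactants: 8 [2,3-bis(benzyloxy)phenyl]methanol
Product: 9 1-(chloromethyl)-2,3-bis(benzyloxy)benzene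
Conditions: SOCl2, CH2Cl2, 0 °C to rt
Reagents that add atoms: thionyl chloride, O=S(Cl)Cl
Why: Deoxychlorination through the chlorosulfite is easy for an electron-rich benzylic alcohol, and aryl benzyl ethers tolerate the HCl formed at this temperature.

Step 7
Reactants: 9 1-(chloromethyl)-2,3-bis(benzyloxy)benzene; 5 1-[4,6-bis(benzyloxy)-3-iodo-2-(triisopropylsilyloxy)phenyl]ethanone
Product: 11 1-{4,6-bis(benzyloxy)-3-[2,3-bis(benzyloxy)benzyl]-2-(triisopropylsilyloxy)phenyl}ethanone, via [2,3-bis(benzyloxy)benzyl]zinc chloride 10 (not isolated)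
Conditions: 9, Zn dust, LiCl, THF, 25 °C; then 5, Pd(OAc)2 (2 mol%), SPhos (4 mol%), THF, 25 to 50 °C
Reagents that add atoms: zinc, [Zn] (held only in 10; no reagent atoms stay in 11)
Why: LiCl-promoted zinc insertion into the benzylic chloride followed by Negishi coupling should join the two halves, since benzylzinc reagents tolerate aryl ketones and the biarylphosphine palladium catalyst accepts a di-ortho-substituted electron-rich aryl iodide.

Step 8
Reactants: 11 1-{4,6-bis(benzyloxy)-3-[2,3-bis(benzyloxy)benzyl]-2-(triisopropylsilyloxy)phenyl}ethanone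
Product: 13 2-diazo-1-{4,6-bis(benzyloxy)-3-[2,3-bis(benzyloxy)benzyl]-2-(triisopropylsilyloxy)phenyl}ethanone, via 4,4,4-trifluoro-1,3-diketone 12 (not isolated)
Conditions: LiN(SiMe3)2, THF, −78 °C; CF3CO2CH2CF3, −78 °C; 5% aq. HCl work-up; then MsN3, Et3N, H2O (1 equiv), MeCN, rt
Reagents that add atoms: 2,2,2-trifluoroethyl trifluoroacetate, O=C(OCC(F)(F)F)C(F)(F)F (CF3CO group, held only in 12); methanesulfonyl azide, CS(=O)(=O)N=[N+]=[N-] (the N2 of 13)
Why: Claisen trifluoroacetylation of the kinetic methyl-ketone enolate activates the methyl group for Regitz-type diazo transfer, and loss of the trifluoroacetyl group as its sulfonamide should give the diazomethyl ketone without acid chloride or diazomethane; the bulky TIPS ether is chosen to resist migration at −78 °C.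

Step 9
Reactants: 13 2-diazo-1-{4,6-bis(benzyloxy)-3-[2,3-bis(benzyloxy)benzyl]-2-(triisopropylsilyloxy)phenyl}ethanone
Product: 14 (2R)-7-(benzyloxy)-6-[2,3-bis(benzyloxy)benzyl]-2-phenyl-5-(triisopropylsilyloxy)chroman-4-one
Conditions: Rh2(5S-MEPY)4 (2 mol%), CH2Cl2, reflux, slow addition of 13
Reagents that add atoms: none
Why: The dirhodium tetracarboxamidate Rh2(5S-MEPY)4, dirhodium tetrakis[methyl (5S)-2-oxopyrrolidine-5-carboxylate], takes N2 from 13 to give an electrophilic carbenoid at the future C3, which inserts through a concerted three-centre, hydride-transfer-like transition state into one benzylic O–CH2 hydrogen of the O-benzyl group on the future C8a oxygen, forming C2–C3. The closest known reaction type is the chiral dirhodium-catalysed intramolecular C–H insertion of 2-alkoxyaryl α-diazoketones to 2-substituted chroman-4-ones. Ring C closes as a six-membered ring by 1,6-insertion, because the 1,5-position is the ether oxygen itself and the C–H that reacts is activated twice, by O1 and by ring B. C2 is set by the chiral carboxamidate ligand sphere, which distinguishes the two enantiotopic benzylic hydrogens (catalyst control, no stereocentre in the substrate). The step needs insertion to win over oxonium-ylide formation with 1,2-benzyl shift and over addition to the benzyl arene, which the weakly electrophilic carboxamidate carbenoid, the poorly basic aryl ether oxygen and slow addition should secure. It also needs closure onto the C8a oxygen only, which holds because the other ortho oxygen carries a TIPS group with no activated C–H and shielded lone pairs, and the remaining benzyl ethers sit para to the acyl group or on the remote catechol ring, out of reach.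

Step 10
Reactants: 14 (2R)-7-(benzyloxy)-6-[2,3-bis(benzyloxy)benzyl]-2-phenyl-5-(triisopropylsilyloxy)chroman-4-one
Product: 15 (2R)-7-(benzyloxy)-6-[2,3-bis(benzyloxy)benzyl]-5-hydroxy-2-phenylchroman-4-one
Conditions: Bu4NF, AcOH (1:1), THF, 0 °C
Reagents that add atoms: none
Why: Fluoride desilylation of an aryl silyl ether peri to a ketone is fast, and the acetic acid buffer should prevent base-induced ring opening to the chalcone, so C2 is not scrambled.

Step 11
Reactants: 15 (2R)-7-(benzyloxy)-6-[2,3-bis(benzyloxy)benzyl]-5-hydroxy-2-phenylchroman-4-one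
Product: 16 (2R)-6-(2,3-dihydroxybenzyl)-5,7-dihydroxy-2-phenylchroman-4-one (CNP0348560.2)
Conditions: H2 (1 atm), 10% Pd/C, EtOAc–MeOH, rt
Reagents that add atoms: none
Why: Catalytic hydrogenolysis should cleave the three primary O-benzyl ethers well before the secondary cyclic C2–O1 bond or the hydrogen-bonded C4 ketone, provided the reaction is stopped at three equivalents of hydrogen, and the neutral medium leaves C2 untouched.

**Compound list**

1 | 2',4',6'-trihydroxyacetophenone | CC(=O)c1c(O)cc(O)cc1O | starting material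
2 | benzyl bromide | BrCc1ccccc1 | starting material
3 | 2',4'-bis(benzyloxy)-6'-hydroxyacetophenone | CC(=O)c1c(O)cc(OCc2ccccc2)cc1OCc1ccccc1 | intermediate
4 | 1-[4,6-bis(benzyloxy)-2-hydroxy-3-iodophenyl]ethanone | CC(=O)c1c(O)c(I)c(OCc2ccccc2)cc1OCc1ccccc1 | intermediate
5 | 1-[4,6-bis(benzyloxy)-3-iodo-2-(triisopropylsilyloxy)phenyl]ethanone | CC(=O)c1c(O[Si](C(C)C)(C(C)C)C(C)C)c(I)c(OCc2ccccc2)cc1OCc1ccccc1 | intermediate
6 | 2,3-dihydroxybenzaldehyde | O=Cc1cccc(O)c1O | starting material
7 | 2,3-bis(benzyloxy)benzaldehyde | O=Cc1cccc(OCc2ccccc2)c1OCc1ccccc1 | intermediate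
8 | [2,3-bis(benzyloxy)phenyl]methanol | OCc1cccc(OCc2ccccc2)c1OCc1ccccc1 | intermediate
9 | 1-(chloromethyl)-2,3-bis(benzyloxy)benzene | ClCc1cccc(OCc2ccccc2)c1OCc1ccccc1 | intermediate
10 | [2,3-bis(benzyloxy)benzyl]zinc chloride | Cl[Zn]Cc1cccc(OCc2ccccc2)c1OCc1ccccc1 | intermediate
11 | 1-{4,6-bis(benzyloxy)-3-[2,3-bis(benzyloxy)benzyl]-2-(triisopropylsilyloxy)phenyl}ethanone | CC(=O)c1c(O[Si](C(C)C)(C(C)C)C(C)C)c(Cc2cccc(OCc3ccccc3)c2OCc2ccccc2)c(OCc2ccccc2)cc1OCc1ccccc1 | intermediate
12 | 1-{4,6-bis(benzyloxy)-3-[2,3-bis(benzyloxy)benzyl]-2-(triisopropylsilyloxy)phenyl}-4,4,4-trifluorobutane-1,3-dione | O=C(CC(=O)C(F)(F)F)c1c(O[Si](C(C)C)(C(C)C)C(C)C)c(Cc2cccc(OCc3ccccc3)c2OCc2ccccc2)c(OCc2ccccc2)cc1OCc1ccccc1 | intermediate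
13 | 2-diazo-1-{4,6-bis(benzyloxy)-3-[2,3-bis(benzyloxy)benzyl]-2-(triisopropylsilyloxy)phenyl}ethanone | [N-]=[N+]=CC(=O)c1c(O[Si](C(C)C)(C(C)C)C(C)C)c(Cc2cccc(OCc3ccccc3)c2OCc2ccccc2)c(OCc2ccccc2)cc1OCc1ccccc1 | intermediate
14 | (2R)-7-(benzyloxy)-6-[2,3-bis(benzyloxy)benzyl]-2-phenyl-5-(triisopropylsilyloxy)chroman-4-one | O=C1C[C@H](c2ccccc2)Oc2cc(OCc3ccccc3)c(Cc3cccc(OCc4ccccc4)c3OCc3ccccc3)c(O[Si](C(C)C)(C(C)C)C(C)C)c21 | intermediate
15 | (2R)-7-(benzyloxy)-6-[2,3-bis(benzyloxy)benzyl]-5-hydroxy-2-phenylchroman-4-one | O=C1C[C@H](c2ccccc2)Oc2cc(OCc3ccccc3)c(Cc3cccc(OCc4ccccc4)c3OCc3ccccc3)c(O)c21 | intermediate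
16 | (2R)-6-(2,3-dihydroxybenzyl)-5,7-dihydroxy-2-phenylchroman-4-one | O=C1C[C@H](c2ccccc2)Oc2cc(O)c(Cc3cccc(O)c3O)c(O)c21 | target

**Step count and risks**

Total step count: 11. Longest linear sequence: 8 steps (steps 1, 2, 3, 7, 8, 9, 10, 11; the branch through steps 4, 5, 6 is equally long).

Steps most likely to fail:

Step 9. The carbenoid may be captured by the lone pair of the C8a ether oxygen, giving an oxonium ylide and, after 1,2-benzyl shift, a five-membered ketone. Selection between the two enantiotopic benzylic hydrogens may also be weak for an acceptor-only ketone carbenoid on a twisted, di-ortho-substituted aryl ring. The fallback closes ring C at O1–C2 and sets C2 by a known asymmetric conjugate addition; it sets out from 11 and returns at 14. MgBr2·OEt2 in toluene–Et2O at reflux cleaves only the benzyl ether that chelates with the ketone, giving 1-{4-(benzyloxy)-3-[2,3-bis(benzyloxy)benzyl]-6-hydroxy-2-(triisopropylsilyloxy)phenyl}ethanone F1. Heating with Me2NCH(OMe)2 gives the (E)-3-(dimethylamino)propenone F2, which closes with TsOH in CH2Cl2 to 7-(benzyloxy)-6-[2,3-bis(benzyloxy)benzyl]-5-(triisopropylsilyloxy)chromen-4-one F3. Addition of PhB(OH)2 to F3 with Pd(OCOCF3)2, a chiral tert-butyl pyridine-oxazoline ligand of the appropriate hand and NH4PF6 in wet ClCH2CH2Cl at 60 °C should give 14.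

Step 2. Iodination may occur partly para to the free phenol, between the two benzyloxy groups, or twice; the para isomer would carry the side chain to C8. The fallback makes the ortho C–C bond by delivery from the phenol oxygen; it sets out from 3 (with aldehyde 7) and returns at 11. Condensation of 3, 7 and PhB(OH)2 with catalytic propionic acid in toluene under water removal gives the 2-phenyl-4-aryl-4H-1,3,2-benzodioxaborin F4, which can only form ortho to the phenol. Ionic hydrogenation with Et3SiH and CF3CO2H in CH2Cl2 gives 1-{4,6-bis(benzyloxy)-3-[2,3-bis(benzyloxy)benzyl]-2-hydroxyphenyl}ethanone F5. Silylation as in step 3 (TIPSOTf, 2,6-lutidine) gives 11.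

Step 8. In the lithium enolate the silyl group may shift from the phenol oxygen to the enolate oxygen, or the hindered silyl ether may be lost in the aqueous amine medium of the diazo transfer. The fallback avoids the enolate; it sets out from 11 and returns at 13. Riley oxidation with SeO2 in aqueous dioxane at 90 °C gives the arylglyoxal F6. TsNHNH2 in THF at 0 °C condenses at the aldehyde carbon to give the mono-tosylhydrazone F7. Et3N in CH2Cl2 then expels p-toluenesulfinate (Bamford–Stevens-type cleavage) to give 13.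

**Further compounds**

F1 | step 9 | 1-{4-(benzyloxy)-3-[2,3-bis(benzyloxy)benzyl]-6-hydroxy-2-(triisopropylsilyloxy)phenyl}ethanone | CC(=O)c1c(O[Si](C(C)C)(C(C)C)C(C)C)c(Cc2cccc(OCc3ccccc3)c2OCc2ccccc2)c(OCc2ccccc2)cc1O
F2 | step 9 | (E)-1-{4-(benzyloxy)-3-[2,3-bis(benzyloxy)benzyl]-6-hydroxy-2-(triisopropylsilyloxy)phenyl}-3-(dimethylamino)prop-2-en-1-one | CN(C)/C=C/C(=O)c1c(O[Si](C(C)C)(C(C)C)C(C)C)c(Cc2cccc(OCc3ccccc3)c2OCc2ccccc2)c(OCc2ccccc2)cc1O
F3 | step 9 | 7-(benzyloxy)-6-[2,3-bis(benzyloxy)benzyl]-5-(triisopropylsilyloxy)chromen-4-one | O=c1ccoc2cc(OCc3ccccc3)c(Cc3cccc(OCc4ccccc4)c3OCc3ccccc3)c(O[Si](C(C)C)(C(C)C)C(C)C)c12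
F4 | step 2 | 1-{5,7-bis(benzyloxy)-4-[2,3-bis(benzyloxy)phenyl]-2-phenyl-4H-1,3,2-benzodioxaborin-8-yl}ethanone (racemic) | CC(=O)c1c2OB(c3ccccc3)OC(c3cccc(OCc4ccccc4)c3OCc3ccccc3)c2c(OCc2ccccc2)cc1OCc1ccccc1
F5 | step 2 | 1-{4,6-bis(benzyloxy)-3-[2,3-bis(benzyloxy)benzyl]-2-hydroxyphenyl}ethanone | CC(=O)c1c(O)c(Cc2cccc(OCc3ccccc3)c2OCc2ccccc2)c(OCc2ccccc2)cc1OCc1ccccc1
F6 | step 8 | 2-{4,6-bis(benzyloxy)-3-[2,3-bis(benzyloxy)benzyl]-2-(triisopropylsilyloxy)phenyl}-2-oxoacetaldehyde | O=CC(=O)c1c(O[Si](C(C)C)(C(C)C)C(C)C)c(Cc2cccc(OCc3ccccc3)c2OCc2ccccc2)c(OCc2ccccc2)cc1OCc1ccccc1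
F7 | step 8 | 2-{4,6-bis(benzyloxy)-3-[2,3-bis(benzyloxy)benzyl]-2-(triisopropylsilyloxy)phenyl}-2-oxoacetaldehyde 1-(4-methylbenzenesulfonyl)hydrazone | Cc1ccc(cc1)S(=O)(=O)NN=CC(=O)c1c(O[Si](C(C)C)(C(C)C)C(C)C)c(Cc2cccc(OCc3ccccc3)c2OCc2ccccc2)c(OCc2ccccc2)cc1OCc1ccccc1
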